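We must decide at 1.5 h how to spend the next 50 min on this flask: wait, take target out, add reagent, or heat.

| setting | larch | alder | flask |
|---|---|---|---|
| solid substrate | 0.19 M | 0.19 M | 0.19 M |
| reagent | 0.209 M | 0.209 M | 0.209 M |
| protic impurity | 0.057 M | 0.057 M | 0.0570 M |
| initiator | 9.5 mM | 9.5 mM | 9.5 mM |
| temperature | 40 °C | 35 °C | 40 °C |
| remark | the very flask that is asked about, followed so far | run made earlier |  |
| time |  |  | 1.5 h |

| run | time / min | target / % | solid substrate / % |
|---|---|---|---|
| larch | 5.00 | 0 | 89 |
| larch | 15.0 | 4 | 67 |
| larch | 25.0 | 11 | 42 |
| larch | 40.0 | 25 | 20 |
| larch | 60.0 | 26 | 0 |
| larch | 80.0 | 25 | 0 |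
| alder | 5.00 | 3 | 87 |
| alder | 15.0 | 3 | 67 |
| alder | 25.0 | 9 | 46 |
| alder | 40.0 | 30 | 26 |
| alder | 60.0 | 28 | 0 |
| alder | 80.0 | 30 | 0 |

(standard deviation of a reading: 2 percentage points)

- violet: change nothing and wait 50 min more
- amber: at 1.5 h take out 90% of the target then present, then wait 50 min
- red: at 1.5 h add reagent, 100% of the amount charged, then wait 50 min
- grey: at 1.5 h raise the temperature by 10 K, then wait 50 min

- solid substrate is a solid; its amount is given per volume of the solution
- target that was removed still counts
- at the start none of the solid substrate is in solution
- additions bring no volume worth counting

- target, in percent of the solid substrate first charged, at 1.5 h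
- what to do for the largest gain in target; "none" if nothing gains more than 2 percentage points (violet / amber / red / grey / none)
- target present, with what was taken out counted in, in percent of the solid substrate first charged, after amber
- target present, with what was taken out counted in, in percent of the solid substrate first charged, after grey

Has target stopped? The larch run is this flask followed so far. Its last readings are 25%, 26% and 25%, a spread inside the scatter of 2 percentage points. So we read a plateau of 25.3% and expect that at 1.5 h.

What stopped it? Between the same readings the solid substrate in larch fell from 20% to 0%, yet target did not follow. So substrate went into solution without becoming target, and we suspect a want of reagent. The colder alder run ends higher than larch, at 30% against 25%, so we expect nothing from heat.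

How much can fresh reagent recover? This reckoning is our own. Suppose the protic impurity destroys dissolved substrate one for one. Then c(protic impurity)/c(solid substrate) = 30.0% of the charge is lost. What remains, 44.7%, we call the recoverable share: charged substrate that is neither target nor lost to the impurity. One more charge of reagent is 110% of the substrate, more than that share. So we choose red and expect a gain of about 44.7%.

The forecast gives 25.5% now, red as best, 26% after amber and 25.5% after grey: “Adding reagent should therefore restart conversion.” It charges the impurity to the reagent, and we charged it to the substrate.

The flask gives 24.8% now. Red gains 44 points, while violet, amber and grey each gain 0 points. Target stands at 24.8% after amber and 24.8% after grey.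

    2 initiating radical → ended chains (k = 3.00 × 10⁸ /M/s, Ea = 10.0 kJ/mol)
    starting material + initiating radical → chain carrier (k = 30500 /M/s, Ea = 26.0 kJ/mol)
    solid substrate ⇌ starting material, rate k3*(cs3 - [starting material]) while solid is left; crystals form when [starting material] > cs3 (solubility = 0.110 M, k = 0.0405 /min)
    starting material + protic impurity → quenched substrate (k = 27.7 /M/min, Ea = 50.0 kJ/mol)
    reagent + chain carrier → target + initiating radical (k = 36800 /M/s, Ea = 11.0 kJ/mol)
    initiator → 2 initiating radical (k = 0.0109 /min, Ea = 95.0 kJ/mol)
    2 reagent → self-condensation product (k = 0.430 /M/min, Ea = 65.0 kJ/mol)
    (constants at 40 °C)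

In the flask at 90.0 min, starting material and chain carrier together stand at 45.2%, against the recoverable share of 44.7% that we reckoned from the readings. Reagent was the limiting reagent, with 0% free, and self-condensation product holds 77.5% of its charge. That loss and the low solubility of starting material act together, each as a part of the reason: in this flask target reaches 69.6% without self-condensation and 66.0% without the solubility limit. In a neighbour flask charged with 0.052 M of reagent, target of 16.3% gives a recoverable share of 53.7%, and starting material and chain carrier there stand at 53.7%.

The data are calculated with made-up constants, and the scatter is random.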